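**Retrosynthetic overview**
1. Feature: ring C (C1–C4 of the 2‑hydroxy‑1,4‑naphthoquinone; oxygen on C1, C2, C4, hydrogen on C3) is a four‑carbon squarate unit that keeps one alkoxy group. C4 sits on C4a, whose ortho carbons are C5 (oxygenated, blocked) and C8a (free).
2. Ring C: the C1–C8a bond is cut back through a six‑electron closure and a four‑electron opening to a 4‑aryl‑2,4‑dimethoxycyclobutenone that already carries rings A and B.
3. Cyclobutenone: aryllithium of the bromo diaryl ketone plus dimethyl squarate, O‑methylation, then a reductive 1,3‑carbonyl transposition that puts hydrogen on C3 and leaves the methoxy group on C2.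
4. Rings A and B: ring A aryllithium (from 3,5‑dimethoxytoluene) plus the ring B aldehyde (from 2‑bromo‑5‑iodophenol by allylation, ortho‑formylation, methylation), then oxidation.
5. Ring D and end: allyl → aldehyde → acetoacetate dianion aldol → oxidation → lactonisation; BBr3 frees all phenols and air converts the 1,2,4‑triol into the hydroxyquinone. Rings A and B are bought; ring C is formed before ring D.

Key step: step 9

Remark (assumptions): atom numbers C1–C8a are those of the target naphthoquinone (C=O at C1/C4, OH at C2/C5, aroyl at C6, pyronylmethyl at C7); the C4 oxygen is carried through the ring expansion as its methyl ether; stereogenic intermediates are racemic because the target is achiral; 2‑bromo‑5‑iodophenol is taken as a catalogue compound.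

Step 1
Reactants: 1 2‑bromo‑5‑iodophenol
Product: 2 5‑allyl‑2‑bromophenol
Conditions: CH2=CHCH2SnBu3 (1.05 equiv), Pd(PPh3)4 (5 mol %), DMF, 65 °C
Reagents that add atoms: allyltributylstannane, C=CC[Sn](CCCC)(CCCC)CCCC
Why: Stille coupling in which palladium inserts into the C–I bond far faster than into the C–Br bond, so only the iodide should be replaced by allyl while the free phenol is tolerated.

Step 2
Reactants: 2 5‑allyl‑2‑bromophenol
Product: 3 6‑allyl‑3‑bromo‑2‑hydroxybenzaldehyde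
Conditions: MgCl2, Et3N, (CH2O)n, MeCN, reflux; then 1 M HCl
Reagents that add atoms: formaldehyde (as paraformaldehyde), C=O
Why: Casnati–Skattebøl ortho‑formylation, in which the magnesium phenoxide delivers formaldehyde to the only free ortho carbon (the other carries bromine) and a second formaldehyde oxidises the benzylic alkoxide to the aldehyde, so the ortho regiochemistry does not depend on an electrophilic halogenation.

Step 3
Reactants: 3 6‑allyl‑3‑bromo‑2‑hydroxybenzaldehyde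
Product: 4 6‑allyl‑3‑bromo‑2‑methoxybenzaldehyde
Conditions: MeI, K2CO3, DMF, rt
Reagents that add atoms: iodomethane, CI
Why: Williamson O‑methylation of the only acidic group, under conditions too mild to move the allyl double bond.

Step 4
Reactants: 5 3,5‑dimethoxytoluene
Product: 6 2‑bromo‑3,5‑dimethoxytoluene
Conditions: NBS, MeCN, 0 °C → rt
Reagents that add atoms: N‑bromosuccinimide, O=C1CCC(=O)N1Br
Why: Electrophilic aromatic bromination at C2, which is para to one methoxy group and less crowded than C4 between the two methoxy groups.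

Step 5
Reactants: 6 2‑bromo‑3,5‑dimethoxytoluene, 4 6‑allyl‑3‑bromo‑2‑methoxybenzaldehyde
Product: 8 (6‑allyl‑3‑bromo‑2‑methoxyphenyl)(2,4‑dimethoxy‑6‑methylphenyl)methanol (racemic), via aryllithium 7 (not isolated)
Conditions: n‑BuLi (1.05 equiv), THF, −78 °C; then 4, −78 → −40 °C; H2O
Reagents that add atoms: none
Why: Bromine–lithium exchange followed by 1,2‑addition of the aryllithium to the aldehyde, which is faster at −78 °C than exchange with the aryl bromide of 4; the carbinol centre is racemic and is removed in step 6.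

Step 6
Reactants: 8 (6‑allyl‑3‑bromo‑2‑methoxyphenyl)(2,4‑dimethoxy‑6‑methylphenyl)methanol
Product: 9 (6‑allyl‑3‑bromo‑2‑methoxyphenyl)(2,4‑dimethoxy‑6‑methylphenyl)methanone
Conditions: DMP, CH2Cl2, rt
Reagents that add atoms: none
Why: Dess–Martin oxidation of the hindered diaryl carbinol under neutral conditions that leave the allyl group and the aryl bromide alone.

Step 7
Reactants: 9 (6‑allyl‑3‑bromo‑2‑methoxyphenyl)(2,4‑dimethoxy‑6‑methylphenyl)methanone, 10 dimethyl squarate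
Product: 13 4‑[4‑allyl‑3‑(2,4‑dimethoxy‑6‑methylbenzoyl)‑2‑methoxyphenyl]‑2,3,4‑trimethoxycyclobut‑2‑en‑1‑one (racemic), via aryllithium 11 (not isolated), via lithium alkoxide 12 (not isolated)
Conditions: n‑BuLi (1.0 equiv), THF, −100 °C, 5 min; cannulated into 10 (1.2 equiv), THF, −78 °C; then CF3SO3Me, −78 → 0 °C
Reagents that add atoms: methyl trifluoromethanesulfonate, COS(=O)(=O)C(F)(F)F
Why: Bromine–lithium exchange ortho to methoxy at −100 °C should outrun any attack on the tetra‑ortho‑substituted ketone, the aryllithium adds 1,2 to one of the two equivalent squarate carbonyls, and the alkoxide is capped in the flask as the methyl ether, giving a racemic quaternary centre that disappears in step 9.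

Step 8
Reactants: 13 4‑[4‑allyl‑3‑(2,4‑dimethoxy‑6‑methylbenzoyl)‑2‑methoxyphenyl]‑2,3,4‑trimethoxycyclobut‑2‑en‑1‑one
Product: 16 4‑[4‑allyl‑3‑(2,4‑dimethoxy‑6‑methylbenzoyl)‑2‑methoxyphenyl]‑2,4‑dimethoxycyclobut‑2‑en‑1‑one (racemic), via cyclobutenol 14 (not isolated), via trifluoroacetate 15 (not isolated)
Conditions: i‑Bu2AlH (1.1 equiv), CH2Cl2, −78 °C; then 2,6‑lutidine, (CF3CO)2O, −78 → 0 °C; then aq. NaHCO3
Reagents that add atoms: water, O
Why: Reductive 1,3‑carbonyl transposition of Stork–Danheiser type, the same reduction‑then‑ionisation sequence that converts squarate esters into semisquarates: the hydride adds to the strained cyclobutenone carbonyl (the shielded diaryl ketone should not compete), the aluminium alkoxide is the only oxygen that can be acylated, its trifluoroacetate ionises with the push of the vinylogous C3 methoxy group (numbering of 13), and water adds at that carbon with loss of methanol, so the old carbonyl carbon becomes the ring CH, the carbon next to the aryl‑bearing carbon becomes the new carbonyl, and the tertiary methyl ether stays.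

Step 9
Reactants: 16 4‑[4‑allyl‑3‑(2,4‑dimethoxy‑6‑methylbenzoyl)‑2‑methoxyphenyl]‑2,4‑dimethoxycyclobut‑2‑en‑1‑one
Product: 19 (3‑allyl‑5‑hydroxy‑1,6,8‑trimethoxynaphthalen‑2‑yl)(2,4‑dimethoxy‑6‑methylphenyl)methanone, via arylvinylketene 17 (not isolated), via dienone 18 (not isolated)
Conditions: degassed p‑xylene (0.02 M), 138 °C, Ar, 2 h
Reagents that add atoms: none
Why: Heat opens the bond between the carbonyl carbon and the aryl‑bearing carbon of the cyclobutenone in a conrotatory four‑electron electrocyclic reaction to the (E)‑arylvinylketene 17, whose ketene carbon closes on the free ortho carbon of ring B in a disrotatory six‑electron electrocyclisation that forms C1–C8a and gives dienone 18, and a proton shift from C8a to oxygen restores both aromatic rings in 19. The closest known reaction is the Moore rearrangement of 4‑aryl‑4‑hydroxy‑ or 4‑alkoxycyclobutenones to 1,4‑dioxygenated naphthalenes. Ring C is the only ring closed, and it is closed by the thermal six‑electron electrocyclisation between the ketene carbon and an arene carbon. No stereocentre remains, because the quaternary carbon of 16 becomes sp2 and the transient C8a centre of 18 is erased by tautomerisation. Two selectivities are needed: torquoselectivity, secured by the C4 methoxy donor rotating outward so that the aryl ring lies cis to the ketene, and site selectivity, secured by the C5 methoxy group, because closure on that substituted ortho carbon cannot aromatise and reverts, leaving C8a as the only productive site. The conditions are neutral, so the shielded diaryl ketone and the allyl group should be untouched.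

Step 10
Reactants: 19 (3‑allyl‑5‑hydroxy‑1,6,8‑trimethoxynaphthalen‑2‑yl)(2,4‑dimethoxy‑6‑methylphenyl)methanone
Product: 20 (3‑allyl‑1,5,6,8‑tetramethoxynaphthalen‑2‑yl)(2,4‑dimethoxy‑6‑methylphenyl)methanone
Conditions: MeI, K2CO3, acetone, 50 °C, Ar
Reagents that add atoms: iodomethane, CI
Why: Williamson methylation of the one free naphthol, which protects the oxidation‑prone hydroquinone monoether for the side‑chain steps.

Step 11
Reactants: 20 (3‑allyl‑1,5,6,8‑tetramethoxynaphthalen‑2‑yl)(2,4‑dimethoxy‑6‑methylphenyl)methanone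
Product: 22 2‑[3‑(2,4‑dimethoxy‑6‑methylbenzoyl)‑4,5,7,8‑tetramethoxynaphthalen‑2‑yl]acetaldehyde, via diol 21 (not isolated)
Conditions: OsO4 (2 mol %), NaIO4 (4 equiv), 2,6‑lutidine, dioxane–H2O 3:1, rt
Reagents that add atoms: sodium periodate, [Na+].[O-]I(=O)(=O)=O (oxygen, relayed by catalytic OsO4)
Why: Lemieux–Johnson cleavage, in which OsO4 dihydroxylates the only isolated alkene and periodate cleaves the diol, with 2,6‑lutidine suppressing over‑oxidation and the arene rings left intact.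

Step 12
Reactants: 22 2‑[3‑(2,4‑dimethoxy‑6‑methylbenzoyl)‑4,5,7,8‑tetramethoxynaphthalen‑2‑yl]acetaldehyde, 23 methyl acetoacetate
Product: 25 methyl 6‑[3‑(2,4‑dimethoxy‑6‑methylbenzoyl)‑4,5,7,8‑tetramethoxynaphthalen‑2‑yl]‑5‑hydroxy‑3‑oxohexanoate (racemic), via dianion 24 (not isolated)
Conditions: 23 (3 equiv), NaH, THF, 0 °C; n‑BuLi, 0 °C; then 22, −78 °C; AcOH
Reagents that add atoms: none
Why: Weiler dianion aldol addition, in which the terminal carbanion of the acetoacetate dianion adds to the aldehyde at −78 °C faster than it enolises it, the shielded diaryl ketone being inert; the new carbinol centre is racemic and is removed in step 13.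

Step 13
Reactants: 25 methyl 6‑[3‑(2,4‑dimethoxy‑6‑methylbenzoyl)‑4,5,7,8‑tetramethoxynaphthalen‑2‑yl]‑5‑hydroxy‑3‑oxohexanoate
Product: 26 methyl 6‑[3‑(2,4‑dimethoxy‑6‑methylbenzoyl)‑4,5,7,8‑tetramethoxynaphthalen‑2‑yl]‑3,5‑dioxohexanoate
Conditions: DMP, CH2Cl2, rt
Reagents that add atoms: none
Why: Dess–Martin oxidation of the secondary alcohol to the 3,5‑diketo ester under neutral conditions.

Step 14
Reactants: 26 methyl 6‑[3‑(2,4‑dimethoxy‑6‑methylbenzoyl)‑4,5,7,8‑tetramethoxynaphthalen‑2‑yl]‑3,5‑dioxohexanoate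
Product: 27 6‑{[3‑(2,4‑dimethoxy‑6‑methylbenzoyl)‑4,5,7,8‑tetramethoxynaphthalen‑2‑yl]methyl}‑4‑hydroxy‑2H‑pyran‑2‑one
Conditions: DBU (1.1 equiv), toluene, rt → 60 °C; then 1 M HCl
Reagents that add atoms: none
Why: Base‑mediated lactonisation of a 3,5‑dioxo ester, in which the enol oxygen of the C5 ketone attacks the ester and methanol is lost to give the 4‑hydroxy‑2‑pyrone (ring D).

Step 15
Reactants: 27 6‑{[3‑(2,4‑dimethoxy‑6‑methylbenzoyl)‑4,5,7,8‑tetramethoxynaphthalen‑2‑yl]methyl}‑4‑hydroxy‑2H‑pyran‑2‑one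
Product: 29 6‑(2,4‑dihydroxy‑6‑methylbenzoyl)‑2,5‑dihydroxy‑7‑[(4‑hydroxy‑2‑oxo‑2H‑pyran‑6‑yl)methyl]naphthalene‑1,4‑dione (CNP0158797.0), via tetrahydroxynaphthalene 28 (not isolated)
Conditions: BBr3 (15 equiv), CH2Cl2, −78 °C → rt; then MeOH, H2O; air (O2), pH 7 phosphate buffer/EtOAc, rt
Reagents that add atoms: none
Why: BBr3 ether cleavage of all six aryl methyl ethers followed by autoxidation of the resulting 1,2,4‑trihydroxynaphthalene unit to the 2‑hydroxy‑1,4‑quinone, so no quinone is exposed to BBr3 and no cerium oxidant meets the free hydroxypyrone.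

**Compound list**
1 | 2‑bromo‑5‑iodophenol | Oc1cc(I)ccc1Br | starting material
2 | 5‑allyl‑2‑bromophenol | Oc1cc(CC=C)ccc1Br | intermediate
3 | 6‑allyl‑3‑bromo‑2‑hydroxybenzaldehyde | O=Cc1c(O)c(Br)ccc1CC=C | intermediate
4 | 6‑allyl‑3‑bromo‑2‑methoxybenzaldehyde | O=Cc1c(OC)c(Br)ccc1CC=C | intermediate
5 | 3,5‑dimethoxytoluene | Cc1cc(OC)cc(OC)c1 | starting material
6 | 2‑bromo‑3,5‑dimethoxytoluene (1‑bromo‑2,4‑dimethoxy‑6‑methylbenzene) | Cc1cc(OC)cc(OC)c1Br | intermediate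
7 | (2,4‑dimethoxy‑6‑methylphenyl)lithium | [Li]c1c(C)cc(OC)cc1OC | intermediate (not isolated)
8 | (6‑allyl‑3‑bromo‑2‑methoxyphenyl)(2,4‑dimethoxy‑6‑methylphenyl)methanol, racemic | Cc1cc(OC)cc(OC)c1C(O)c1c(CC=C)ccc(Br)c1OC | intermediate
9 | (6‑allyl‑3‑bromo‑2‑methoxyphenyl)(2,4‑dimethoxy‑6‑methylphenyl)methanone | Cc1cc(OC)cc(OC)c1C(=O)c1c(CC=C)ccc(Br)c1OC | intermediate
10 | dimethyl squarate (3,4‑dimethoxycyclobut‑3‑ene‑1,2‑dione) | COC1=C(OC)C(=O)C1=O | starting material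
11 | [4‑allyl‑3‑(2,4‑dimethoxy‑6‑methylbenzoyl)‑2‑methoxyphenyl]lithium | Cc1cc(OC)cc(OC)c1C(=O)c1c(CC=C)ccc([Li])c1OC | intermediate (not isolated)
12 | lithium 1‑[4‑allyl‑3‑(2,4‑dimethoxy‑6‑methylbenzoyl)‑2‑methoxyphenyl]‑2,3‑dimethoxy‑4‑oxocyclobut‑2‑en‑1‑olate, racemic | Cc1cc(OC)cc(OC)c1C(=O)c1c(CC=C)ccc(c1OC)C1([O-])C(OC)=C(OC)C1=O.[Li+] | intermediate (not isolated)
13 | 4‑[4‑allyl‑3‑(2,4‑dimethoxy‑6‑methylbenzoyl)‑2‑methoxyphenyl]‑2,3,4‑trimethoxycyclobut‑2‑en‑1‑one, racemic | Cc1cc(OC)cc(OC)c1C(=O)c1c(CC=C)ccc(c1OC)C1(OC)C(OC)=C(OC)C1=O | intermediate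
14 | 4‑[4‑allyl‑3‑(2,4‑dimethoxy‑6‑methylbenzoyl)‑2‑methoxyphenyl]‑2,3,4‑trimethoxycyclobut‑2‑en‑1‑ol (present as its aluminium alkoxide; racemic mixture of diastereomers) | Cc1cc(OC)cc(OC)c1C(=O)c1c(CC=C)ccc(c1OC)C1(OC)C(OC)=C(OC)C1O | intermediate (not isolated)
15 | 4‑[4‑allyl‑3‑(2,4‑dimethoxy‑6‑methylbenzoyl)‑2‑methoxyphenyl]‑2,3,4‑trimethoxycyclobut‑2‑en‑1‑yl trifluoroacetate (racemic mixture of diastereomers) | Cc1cc(OC)cc(OC)c1C(=O)c1c(CC=C)ccc(c1OC)C1(OC)C(OC)=C(OC)C1OC(=O)C(F)(F)F | intermediate (not isolated)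
16 | 4‑[4‑allyl‑3‑(2,4‑dimethoxy‑6‑methylbenzoyl)‑2‑methoxyphenyl]‑2,4‑dimethoxycyclobut‑2‑en‑1‑one, racemic (key‑step precursor) | Cc1cc(OC)cc(OC)c1C(=O)c1c(CC=C)ccc(c1OC)C1(OC)C=C(OC)C1=O | intermediate
17 | (3E)‑4‑[4‑allyl‑3‑(2,4‑dimethoxy‑6‑methylbenzoyl)‑2‑methoxyphenyl]‑2,4‑dimethoxybuta‑1,3‑dien‑1‑one | Cc1cc(OC)cc(OC)c1C(=O)c1c(CC=C)ccc(c1OC)/C(OC)=C\C(OC)=C=O | intermediate (not isolated)
18 | 7‑allyl‑6‑(2,4‑dimethoxy‑6‑methylbenzoyl)‑2,4,5‑trimethoxy‑8aH‑naphthalen‑1‑one, racemic | O=C1C(OC)=CC(OC)=C2C(OC)=C(C(=O)c3c(C)cc(OC)cc3OC)C(CC=C)=CC12 | intermediate (not isolated)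
19 | (3‑allyl‑5‑hydroxy‑1,6,8‑trimethoxynaphthalen‑2‑yl)(2,4‑dimethoxy‑6‑methylphenyl)methanone (key‑step product) | Cc1cc(OC)cc(OC)c1C(=O)c1c(CC=C)cc2c(O)c(OC)cc(OC)c2c1OC | intermediate
20 | (3‑allyl‑1,5,6,8‑tetramethoxynaphthalen‑2‑yl)(2,4‑dimethoxy‑6‑methylphenyl)methanone | Cc1cc(OC)cc(OC)c1C(=O)c1c(CC=C)cc2c(OC)c(OC)cc(OC)c2c1OC | intermediate
21 | [3‑(2,3‑dihydroxypropyl)‑1,5,6,8‑tetramethoxynaphthalen‑2‑yl](2,4‑dimethoxy‑6‑methylphenyl)methanone, racemic | Cc1cc(OC)cc(OC)c1C(=O)c1c(CC(O)CO)cc2c(OC)c(OC)cc(OC)c2c1OC | intermediate (not isolated)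
22 | 2‑[3‑(2,4‑dimethoxy‑6‑methylbenzoyl)‑4,5,7,8‑tetramethoxynaphthalen‑2‑yl]acetaldehyde | Cc1cc(OC)cc(OC)c1C(=O)c1c(CC=O)cc2c(OC)c(OC)cc(OC)c2c1OC | intermediate
23 | methyl acetoacetate | CC(=O)CC(=O)OC | starting material
24 | methyl acetoacetate dianion (sodium lithium salt) | [CH2-]C(=O)[CH-]C(=O)OC.[Na+].[Li+] | intermediate (not isolated)
25 | methyl 6‑[3‑(2,4‑dimethoxy‑6‑methylbenzoyl)‑4,5,7,8‑tetramethoxynaphthalen‑2‑yl]‑5‑hydroxy‑3‑oxohexanoate, racemic | Cc1cc(OC)cc(OC)c1C(=O)c1c(CC(O)CC(=O)CC(=O)OC)cc2c(OC)c(OC)cc(OC)c2c1OC | intermediate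
26 | methyl 6‑[3‑(2,4‑dimethoxy‑6‑methylbenzoyl)‑4,5,7,8‑tetramethoxynaphthalen‑2‑yl]‑3,5‑dioxohexanoate | Cc1cc(OC)cc(OC)c1C(=O)c1c(CC(=O)CC(=O)CC(=O)OC)cc2c(OC)c(OC)cc(OC)c2c1OC | intermediate
27 | 6‑{[3‑(2,4‑dimethoxy‑6‑methylbenzoyl)‑4,5,7,8‑tetramethoxynaphthalen‑2‑yl]methyl}‑4‑hydroxy‑2H‑pyran‑2‑one | Cc1cc(OC)cc(OC)c1C(=O)c1c(Cc3cc(O)cc(=O)o3)cc2c(OC)c(OC)cc(OC)c2c1OC | intermediate
28 | 6‑{[3‑(2,4‑dihydroxy‑6‑methylbenzoyl)‑4,5,7,8‑tetrahydroxynaphthalen‑2‑yl]methyl}‑4‑hydroxy‑2H‑pyran‑2‑one | Cc1cc(O)cc(O)c1C(=O)c1c(Cc3cc(O)cc(=O)o3)cc2c(O)c(O)cc(O)c2c1O | intermediate (not isolated)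
29 | 6‑(2,4‑dihydroxy‑6‑methylbenzoyl)‑2,5‑dihydroxy‑7‑[(4‑hydroxy‑2‑oxo‑2H‑pyran‑6‑yl)methyl]naphthalene‑1,4‑dione (CNP0158797.0) | Cc1cc(O)cc(O)c1C(=O)c1c(Cc2cc(O)cc(=O)o2)cc2c(c1O)C(=O)C=C(O)C2=O | target

**Step count and risks**
Total step count: 15. Longest linear sequence: 14 steps (1 to 29 through steps 1–3 and 5–15; step 4 is a one‑step side branch to 6).

Steps most likely to fail:

1. Step 8 (reductive transposition). The cyclobutenyl alkoxide may ring‑open before it is acylated, ionisation may occur at the tertiary methyl ether instead of the trifluoroacetate, or the diaryl ketone may be partly reduced. Fallback, setting out from 10 and 9 and returning at 16, puts the hydride in before the aryl group. 10 is reduced with LiAlH(OtBu)3 (THF, −78 °C) to 4‑hydroxy‑2,3‑dimethoxycyclobut‑2‑en‑1‑one F1. F1 is ionised with BF3·OEt2 in MeOH and trapped at the methoxy‑bearing terminus as 3,4,4‑trimethoxycyclobut‑2‑en‑1‑one F2. Aryllithium 11 (from 9 as in step 7) adds to the only carbonyl of F2 and CF3SO3Me caps the alkoxide, giving [6‑allyl‑2‑methoxy‑3‑(1,3,4,4‑tetramethoxycyclobut‑2‑en‑1‑yl)phenyl](2,4‑dimethoxy‑6‑methylphenyl)methanone F3. The ketal of F3 is hydrolysed with oxalic acid on wet silica gel at 0 °C to 16. The point to watch is that acid can instead ionise the aryl‑bearing carbon and give the 1,3‑transposed enone, which is why this is not the main route.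

2. Step 9 (key step). The six‑electron closure onto the crowded, acyl‑substituted ring B may be slow enough that the ketene is lost to dimerisation or adventitious nucleophiles, and a minor inward rotation of the methoxy group would give open‑chain by‑products. Fallback, setting out from 4 and returning at 20, runs the ring expansion before ring A is attached; it also removes the halogen–lithium exchange next to a ketone in step 7.
 - 4 is converted with HC(OMe)3 and TsOH (cat.) in MeOH into 1‑allyl‑4‑bromo‑2‑(dimethoxymethyl)‑3‑methoxybenzene F4.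
 - n‑BuLi, then 10, then CF3SO3Me give 4‑[4‑allyl‑3‑(dimethoxymethyl)‑2‑methoxyphenyl]‑2,3,4‑trimethoxycyclobut‑2‑en‑1‑one F5.
 - i‑Bu2AlH, then (CF3CO)2O/2,6‑lutidine and aq. NaHCO3 give 4‑[4‑allyl‑3‑(dimethoxymethyl)‑2‑methoxyphenyl]‑2,4‑dimethoxycyclobut‑2‑en‑1‑one F6.
 - Thermolysis in p‑xylene at 138 °C gives 7‑allyl‑6‑(dimethoxymethyl)‑2,4,5‑trimethoxynaphthalen‑1‑ol F7.
 - MeI/K2CO3 gives 3‑allyl‑2‑(dimethoxymethyl)‑1,5,6,8‑tetramethoxynaphthalene F8.
 - 1 M HCl in THF frees 3‑allyl‑1,5,6,8‑tetramethoxy‑2‑naphthaldehyde F9.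
 - Aryllithium 7 adds to give (3‑allyl‑1,5,6,8‑tetramethoxynaphthalen‑2‑yl)(2,4‑dimethoxy‑6‑methylphenyl)methanol F10, and DMP oxidation gives 20.

3. Step 15 (global demethylation and oxidation). Ether cleavage may stop short at the crowded peri positions, and the unprotected polyphenol may over‑oxidise or condense during the aerobic work‑up. Fallback, setting out from 27 and returning at 29, fixes the quinone oxidation level first while everything else is capped. The pyrone hydroxyl of 27 is methylated (Me2SO4, K2CO3, acetone) to 6‑{[3‑(2,4‑dimethoxy‑6‑methylbenzoyl)‑4,5,7,8‑tetramethoxynaphthalen‑2‑yl]methyl}‑4‑methoxy‑2H‑pyran‑2‑one F11. (NH4)2Ce(NO3)6 in MeCN–H2O at 0 °C removes the C1 and C4 methyl groups oxidatively to give 6‑(2,4‑dimethoxy‑6‑methylbenzoyl)‑2,5‑dimethoxy‑7‑[(4‑methoxy‑2‑oxo‑2H‑pyran‑6‑yl)methyl]naphthalene‑1,4‑dione F12. BBr3 in CH2Cl2 then cleaves the five remaining methyl ethers to 29.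

**Further compounds**
F1 | step 8 | 4‑hydroxy‑2,3‑dimethoxycyclobut‑2‑en‑1‑one (racemic) | COC1=C(OC)C(O)C1=O
F2 | step 8 | 3,4,4‑trimethoxycyclobut‑2‑en‑1‑one | COC1=CC(=O)C1(OC)OC
F3 | step 8 | [6‑allyl‑2‑methoxy‑3‑(1,3,4,4‑tetramethoxycyclobut‑2‑en‑1‑yl)phenyl](2,4‑dimethoxy‑6‑methylphenyl)methanone (racemic) | Cc1cc(OC)cc(OC)c1C(=O)c1c(CC=C)ccc(c1OC)C1(OC)C=C(OC)C1(OC)OC
F4 | step 9 | 1‑allyl‑4‑bromo‑2‑(dimethoxymethyl)‑3‑methoxybenzene | COC(OC)c1c(OC)c(Br)ccc1CC=C
F5 | step 9 | 4‑[4‑allyl‑3‑(dimethoxymethyl)‑2‑methoxyphenyl]‑2,3,4‑trimethoxycyclobut‑2‑en‑1‑one (racemic) | COC(OC)c1c(CC=C)ccc(c1OC)C1(OC)C(OC)=C(OC)C1=O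
F6 | step 9 | 4‑[4‑allyl‑3‑(dimethoxymethyl)‑2‑methoxyphenyl]‑2,4‑dimethoxycyclobut‑2‑en‑1‑one (racemic) | COC(OC)c1c(CC=C)ccc(c1OC)C1(OC)C=C(OC)C1=O
F7 | step 9 | 7‑allyl‑6‑(dimethoxymethyl)‑2,4,5‑trimethoxynaphthalen‑1‑ol | COC(OC)c1c(CC=C)cc2c(O)c(OC)cc(OC)c2c1OC
F8 | step 9 | 3‑allyl‑2‑(dimethoxymethyl)‑1,5,6,8‑tetramethoxynaphthalene | COC(OC)c1c(CC=C)cc2c(OC)c(OC)cc(OC)c2c1OC
F9 | step 9 | 3‑allyl‑1,5,6,8‑tetramethoxy‑2‑naphthaldehyde | O=Cc1c(CC=C)cc2c(OC)c(OC)cc(OC)c2c1OC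
F10 | step 9 | (3‑allyl‑1,5,6,8‑tetramethoxynaphthalen‑2‑yl)(2,4‑dimethoxy‑6‑methylphenyl)methanol (racemic) | Cc1cc(OC)cc(OC)c1C(O)c1c(CC=C)cc2c(OC)c(OC)cc(OC)c2c1OC
F11 | step 15 | 6‑{[3‑(2,4‑dimethoxy‑6‑methylbenzoyl)‑4,5,7,8‑tetramethoxynaphthalen‑2‑yl]methyl}‑4‑methoxy‑2H‑pyran‑2‑one | Cc1cc(OC)cc(OC)c1C(=O)c1c(Cc3cc(OC)cc(=O)o3)cc2c(OC)c(OC)cc(OC)c2c1OC
F12 | step 15 | 6‑(2,4‑dimethoxy‑6‑methylbenzoyl)‑2,5‑dimethoxy‑7‑[(4‑methoxy‑2‑oxo‑2H‑pyran‑6‑yl)methyl]naphthalene‑1,4‑dione | Cc1cc(OC)cc(OC)c1C(=O)c1c(Cc3cc(OC)cc(=O)o3)cc2c(c1OC)C(=O)C=C(OC)C2=O
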